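**Plan**

1. Retrosynthesis: the C2 ketone goes back to a silyl-protected carbinol, and the 8-acetate/6,12-lactone to the isomeric 8,12-lactone with a free C6 hydroxyl (acyl transfer). The ring bond C6–C7 (lactone carbinol carbon to the carbon carrying the α-methylene unit) is then cut, opening the ten-membered ring to the acyclic enal 22.
2. Enabling feature: C7–C11(=C13H2)–C12 of the α-methylene-γ-lactone is the retron of a 2-carboxyallyl-metal addition to a C6 aldehyde. The oxygen on the neighbouring C8 lets this allyl donor be stored as a five-membered 8,12-butenolide (O–C8–C7=C11–C12), a temporary ring that locks the donor geometry and holds the one controlling stereocentre.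
3. Forward order: the chain is built linearly (C8–C9 by Barbier allylation, C10–C1 and C3–C4 through an epichlorohydrin linchpin, C4=C5 from an alkyne, the butenolide by ring-closing metathesis). The ten-membered carbocycle is closed last at C6–C7; then the lactone is moved from O8 to O6, O8 is acetylated and C2 is oxidised.
4. Stereochemistry: C8 comes from a Sharpless kinetic resolution; C7 and C6 are relayed from C8 in the ring closure; the C4=C5 geometry comes from trans-hydroalumination/iodination; the C2 carbinol centre is a placeholder and is erased.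

Key step: step 14

Remark: locants C1–C15 follow germacrane numbering of the target (ring C1–C10, lactone carbons C11–C13, C14 the methylidene carbon on C10, C15 the acetoxymethyl carbon on C4); the C2 carbinol configuration is arbitrary because it is oxidised in the last step.

**Route**

Step 1
Reactants: 1 2,3-dibromoprop-1-ene; 2 acrolein
Product: 3 rac-5-bromohexa-1,5-dien-3-ol
Conditions: In powder, THF/H2O (1:1), rt
Reagents that add atoms: none
Why: Indium-mediated Barbier 2-bromoallylation in water adds the allylindium species formed at the allylic C–Br bond of 1 to the aldehyde in a 1,2-fashion and leaves the vinylic bromide untouched, giving the racemic carbinol.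

Step 2
Reactants: 3 rac-5-bromohexa-1,5-dien-3-ol
Product: 4 (3S)-5-bromohexa-1,5-dien-3-ol
Conditions: Ti(OiPr)4 (0.1 equiv), D-(−)-diisopropyl tartrate (0.15 equiv), t-BuOOH (0.6 equiv), 4 Å molecular sieves, CH2Cl2, −20 °C
Reagents that add atoms: none
Why: Sharpless kinetic resolution, in which the D-(−)-tartrate catalyst epoxidises the vinyl group of the (R)-carbinol quickly and leaves the (S)-enantiomer, the future C8 centre, behind.

Step 3
Reactants: 4 (3S)-5-bromohexa-1,5-dien-3-ol
Product: 5 {[(3S)-5-bromohexa-1,5-dien-3-yl]oxy}triethylsilane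
Conditions: Et3SiCl, imidazole, CH2Cl2, 0 °C
Reagents that add atoms: chlorotriethylsilane, CC[Si](Cl)(CC)CC
Why: Standard silylation; the triethylsilyl ether tolerates the organomagnesium, organolithium and hydride steps and can later be removed together with a primary silyl ether.

Step 4
Reactants: 5 {[(3S)-5-bromohexa-1,5-dien-3-yl]oxy}triethylsilane; 6 (S)-epichlorohydrin
Product: 9 triethyl({(3S)-5-{[(2S)-oxiran-2-yl]methyl}hexa-1,5-dien-3-yl}oxy)silane, via alkenylmagnesium bromide 7 (not isolated), via chlorohydrin 8 (not isolated)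
Conditions: Mg, THF, 45 °C; then CuI (10 mol %), 6, −40 °C; then powdered NaOH, Et2O, rt
Reagents that add atoms: none
Why: Copper-catalysed epoxide opening by the alkenyl Grignard reagent at the CH2 terminus of 6 forms C10–C1, and base closes the chlorohydrin to the new epoxide, so the carbinol carbon of 6 becomes C2 with its configuration untouched.

Step 5
Reactants: 9 triethyl({(3S)-5-{[(2S)-oxiran-2-yl]methyl}hexa-1,5-dien-3-yl}oxy)silane; 10 trimethyl(prop-2-yn-1-yloxy)silane
Product: 13 (5S,9S)-7-methylidene-9-[(triethylsilyl)oxy]undec-10-en-2-yne-1,5-diol, via lithium acetylide 11 (not isolated), via trimethylsilyl ether 12 (not isolated)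
Conditions: 10, n-BuLi, THF, −78 °C; BF3·OEt2, then 9, −78 °C; then K2CO3, MeOH, 0 °C
Reagents that add atoms: none
Why: Yamaguchi–Hirao alkynylation, in which the lithium acetylide attacks the BF3-activated terminal epoxide at CH2 to form C3–C4 and the C2 carbinol, and the labile trimethylsilyl ether is lost in the basic methanolic work-up.

Step 6
Reactants: 13 (5S,9S)-7-methylidene-9-[(triethylsilyl)oxy]undec-10-en-2-yne-1,5-diol
Product: 15 (2Z,5S,9S)-3-iodo-7-methylidene-9-[(triethylsilyl)oxy]undeca-2,10-diene-1,5-diol, via alkenylalanate 14 (not isolated)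
Conditions: NaAlH2(OCH2CH2OMe)2, THF, 0 °C to rt; then I2, THF, −78 °C
Reagents that add atoms: iodine, II
Why: Hydroxyl-directed trans-hydroalumination of the propargylic alcohol places aluminium on C4 cis to C6 and hydrogen on C5, and iodinolysis with retention gives the (Z)-alkenyl iodide that fixes the C4=C5 geometry.

Step 7
Reactants: 15 (2Z,5S,9S)-3-iodo-7-methylidene-9-[(triethylsilyl)oxy]undeca-2,10-diene-1,5-diol
Product: 16 (2Z,5S,9S)-1,5-bis[(tert-butyldimethylsilyl)oxy]-3-iodo-7-methylidene-9-[(triethylsilyl)oxy]undeca-2,10-diene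
Conditions: t-BuMe2SiCl, imidazole, DMF, rt
Reagents that add atoms: tert-butyldimethylsilyl chloride, CC(C)(C)[Si](C)(C)Cl
Why: Routine bis-silylation, so that C2 stays masked to the end and the primary C6 ether can be released selectively later.

Step 8
Reactants: 16 (2Z,5S,9S)-1,5-bis[(tert-butyldimethylsilyl)oxy]-3-iodo-7-methylidene-9-[(triethylsilyl)oxy]undeca-2,10-diene
Product: 17 (2Z,5S,9S)-1,5-bis[(tert-butyldimethylsilyl)oxy]-3-(hydroxymethyl)-7-methylidene-9-[(triethylsilyl)oxy]undeca-2,10-diene
Conditions: Bu3SnCH2OH, Pd(PPh3)4 (5 mol %), 1,4-dioxane, 90 °C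
Reagents that add atoms: (tributylstannyl)methanol, CCCC[Sn](CCCC)(CCCC)CO
Why: Stille coupling transfers the hydroxymethyl group from tin to the alkenyl iodide with retention of alkene geometry, installing C15 cis to C6.

Step 9
Reactants: 17 (2Z,5S,9S)-1,5-bis[(tert-butyldimethylsilyl)oxy]-3-(hydroxymethyl)-7-methylidene-9-[(triethylsilyl)oxy]undeca-2,10-diene
Product: 18 (2Z,5S,9S)-3-(acetoxymethyl)-1,5-bis[(tert-butyldimethylsilyl)oxy]-7-methylidene-9-[(triethylsilyl)oxy]undeca-2,10-diene
Conditions: Ac2O, pyridine, DMAP (cat.), CH2Cl2, rt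
Reagents that add atoms: acetic anhydride, CC(=O)OC(C)=O
Why: Routine acetylation of the only free hydroxyl gives the C15 acetate of the target.

Step 10
Reactants: 18 (2Z,5S,9S)-3-(acetoxymethyl)-1,5-bis[(tert-butyldimethylsilyl)oxy]-7-methylidene-9-[(triethylsilyl)oxy]undeca-2,10-diene
Product: 19 (2Z,5S,9S)-3-(acetoxymethyl)-5-[(tert-butyldimethylsilyl)oxy]-7-methylideneundeca-2,10-diene-1,9-diol
Conditions: camphorsulfonic acid (10 mol %), MeOH/CH2Cl2 (1:1), 0 °C
Reagents that add atoms: none
Why: Acid-catalysed methanolysis removes the primary allylic tert-butyldimethylsilyl ether and the secondary triethylsilyl ether, both far more labile than the secondary tert-butyldimethylsilyl ether at C2.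

Step 11
Reactants: 19 (2Z,5S,9S)-3-(acetoxymethyl)-5-[(tert-butyldimethylsilyl)oxy]-7-methylideneundeca-2,10-diene-1,9-diol
Product: 20 (2Z,5S,9S)-3-(acetoxymethyl)-5-[(tert-butyldimethylsilyl)oxy]-9-hydroxy-7-methylideneundeca-2,10-dienal
Conditions: TEMPO (10 mol %), PhI(OAc)2, CH2Cl2, rt
Reagents that add atoms: none
Why: The oxoammonium oxidation (TEMPO/PhI(OAc)2) takes the primary allylic alcohol selectively in the presence of the secondary one and should give the (Z)-enal without isomerisation.

Step 12
Reactants: 20 (2Z,5S,9S)-3-(acetoxymethyl)-5-[(tert-butyldimethylsilyl)oxy]-9-hydroxy-7-methylideneundeca-2,10-dienal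
Product: 21 (3S,7S,9Z)-9-(acetoxymethyl)-7-[(tert-butyldimethylsilyl)oxy]-5-methylidene-11-oxoundeca-1,9-dien-3-yl 2-(bromomethyl)prop-2-enoate
Conditions: 2-(bromomethyl)acrylic acid, DCC, DMAP (10 mol %), CH2Cl2, 0 °C
Reagents that add atoms: 2-(bromomethyl)acrylic acid, C=C(CBr)C(=O)O
Why: Steglich esterification of the remaining secondary alcohol installs the acrylate that supplies C11, C12 and C13.

Step 13
Reactants: 21 (3S,7S,9Z)-9-(acetoxymethyl)-7-[(tert-butyldimethylsilyl)oxy]-5-methylidene-11-oxoundeca-1,9-dien-3-yl 2-(bromomethyl)prop-2-enoate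
Product: 22 (2Z,5S)-3-(acetoxymethyl)-7-{[(2S)-4-(bromomethyl)-5-oxo-2,5-dihydrofuran-2-yl]methyl}-5-[(tert-butyldimethylsilyl)oxy]octa-2,7-dienal
Conditions: second-generation Hoveyda–Grubbs catalyst (5 mol %), toluene (5 mM), 80 °C
Reagents that add atoms: none
Why: Ring-closing metathesis of the terminal vinyl group with the acrylate alkene closes the five-membered butenolide, as known for allyl 2-(bromomethyl)acrylates, while the enal and the 1,1-disubstituted alkene could only give a four-membered or a tetrasubstituted six-membered ring and stay out.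

Step 14
Reactants: 22 (2Z,5S)-3-(acetoxymethyl)-7-{[(2S)-4-(bromomethyl)-5-oxo-2,5-dihydrofuran-2-yl]methyl}-5-[(tert-butyldimethylsilyl)oxy]octa-2,7-dienal
Product: 23 (2S,4Z,6R,7S,8S)-15-acetoxy-2-[(tert-butyldimethylsilyl)oxy]-6-hydroxygermacra-4,10(14),11(13)-trien-12,8-olide
Conditions: CrCl2 (8 equiv), THF, rt, slow addition of 22 (final 2 mM); aqueous work-up
Reagents that add atoms: none
Why: Two equivalents of CrCl2 reduce the allylic C13–Br bond of the 3-(bromomethyl)butenolide to an allylchromium species of trivalent chromium, which makes C7 (the butenolide β-carbon, an electrophilic site in 22) nucleophilic, so that it adds to the equally electrophilic aldehyde carbon C6 with allyl transposition through a six-membered chair transition state and leaves the C11=C13 exocyclic alkene. The closest known reaction type is the intramolecular Nozaki–Hiyama–Kishi (chromium Barbier) allylation of aldehydes by 2-(alkoxycarbonyl)allyl bromides used to close ten-membered germacranolide rings, here with the 3-(bromomethyl)furan-2(5H)-one donor known from intermolecular Barbier reactions. The ten-membered carbocycle C1–C10 is closed in a 10-exo-trig mode (C7 onto the C6=O group, oxygen outside the new ring). C7 is controlled by the existing C8 centre, because the aldehyde is delivered to the butenolide face anti to the C9 branch (C7–C8 trans), and C6 is controlled by the chair transition state, in which the ring-locked donor has C8 trans to the CH2–Cr carbon (E-crotyl type) and the C5 alkenyl group equatorial, which gives the anti C6–OH/C7–C8 relationship of the (6R,7S,8S) isomer. The step needs aldehyde-only addition, γ-attack and ring closure instead of oligomerisation: organochromium reagents ignore lactones and acetates and react at the γ-carbon, the C2 ketone is masked as a silyl ether so that no enolisable vinylogous 1,3-dicarbonyl is present, and slow addition at 2 mM keeps the reaction intramolecular.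

Step 15
Reactants: 23 (2S,4Z,6R,7S,8S)-15-acetoxy-2-[(tert-butyldimethylsilyl)oxy]-6-hydroxygermacra-4,10(14),11(13)-trien-12,8-olide
Product: 24 (2S,4Z,6R,7R,8S)-15-acetoxy-2-[(tert-butyldimethylsilyl)oxy]-8-hydroxygermacra-4,10(14),11(13)-trien-12,6-olide
Conditions: DBU (0.2 equiv), CH2Cl2, rt; recovered 23 is resubmitted
Reagents that add atoms: none
Why: Base-catalysed translactonisation, in which the C6 hydroxyl attacks the adjacent lactone carbonyl through a five-membered tetrahedral intermediate and releases O8 with no change at C6, C7 or C8; the equilibrium should favour the trans-6,12-olide on the allylic carbon, and separation with recycling of 23 drains it in any case.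

Step 16
Reactants: 24 (2S,4Z,6R,7R,8S)-15-acetoxy-2-[(tert-butyldimethylsilyl)oxy]-8-hydroxygermacra-4,10(14),11(13)-trien-12,6-olide
Product: 25 (2S,4Z,6R,7R,8S)-8,15-diacetoxy-2-[(tert-butyldimethylsilyl)oxy]germacra-4,10(14),11(13)-trien-12,6-olide
Conditions: Ac2O, pyridine, DMAP (cat.), CH2Cl2, 0 °C
Reagents that add atoms: acetic anhydride, CC(=O)OC(C)=O
Why: Routine acetylation of the liberated C8 hydroxyl installs the second acetate and freezes the lactone at O6.

Step 17
Reactants: 25 (2S,4Z,6R,7R,8S)-8,15-diacetoxy-2-[(tert-butyldimethylsilyl)oxy]germacra-4,10(14),11(13)-trien-12,6-olide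
Product: 26 (2S,4Z,6R,7R,8S)-8,15-diacetoxy-2-hydroxygermacra-4,10(14),11(13)-trien-12,6-olide
Conditions: HF·pyridine, THF, 0 °C to rt
Reagents that add atoms: none
Why: Fluoride-mediated cleavage of the last silyl ether under conditions mild enough for the α-methylene lactone and both acetates.

Step 18
Reactants: 26 (2S,4Z,6R,7R,8S)-8,15-diacetoxy-2-hydroxygermacra-4,10(14),11(13)-trien-12,6-olide
Product: 27 (4Z,6R,7R,8S)-8,15-diacetoxy-2-oxogermacra-4,10(14),11(13)-trien-12,6-olide (CNP0183179.1)
Conditions: Dess–Martin periodinane, NaHCO3, CH2Cl2, 0 °C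
Reagents that add atoms: none
Why: Buffered Dess–Martin oxidation converts the C2 carbinol into the ketone under neutral conditions that should not move the two β,γ-double bonds into conjugation, and it erases the placeholder stereocentre.

**Compound list**

1 | 2,3-dibromoprop-1-ene | BrCC(Br)=C | starting material
2 | acrolein | C=CC=O | starting material
3 | rac-5-bromohexa-1,5-dien-3-ol | C=CC(O)CC(Br)=C | intermediate
4 | (3S)-5-bromohexa-1,5-dien-3-ol | C=C[C@@H](O)CC(Br)=C | intermediate
5 | {[(3S)-5-bromohexa-1,5-dien-3-yl]oxy}triethylsilane | C=C[C@@H](O[Si](CC)(CC)CC)CC(Br)=C | intermediate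
6 | (S)-epichlorohydrin, (2S)-2-(chloromethyl)oxirane | ClC[C@@H]1CO1 | starting material
7 | {(4S)-4-[(triethylsilyl)oxy]hexa-1,5-dien-2-yl}magnesium bromide | C=C[C@@H](O[Si](CC)(CC)CC)CC(=C)[Mg]Br | intermediate
8 | (2S,6S)-1-chloro-4-methylidene-6-[(triethylsilyl)oxy]oct-7-en-2-ol (formed as its magnesium alkoxide) | C=C[C@@H](O[Si](CC)(CC)CC)CC(=C)C[C@H](O)CCl | intermediate
9 | triethyl({(3S)-5-{[(2S)-oxiran-2-yl]methyl}hexa-1,5-dien-3-yl}oxy)silane | C=C[C@@H](O[Si](CC)(CC)CC)CC(=C)C[C@H]1CO1 | intermediate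
10 | trimethyl(prop-2-yn-1-yloxy)silane | C#CCO[Si](C)(C)C | starting material
11 | lithium 3-[(trimethylsilyl)oxy]prop-1-yn-1-ide | [Li]C#CCO[Si](C)(C)C | intermediate
12 | (5S,9S)-7-methylidene-9-[(triethylsilyl)oxy]-1-[(trimethylsilyl)oxy]undec-10-en-2-yn-5-ol | C=C[C@@H](O[Si](CC)(CC)CC)CC(=C)C[C@H](O)CC#CCO[Si](C)(C)C | intermediate
13 | (5S,9S)-7-methylidene-9-[(triethylsilyl)oxy]undec-10-en-2-yne-1,5-diol | C=C[C@@H](O[Si](CC)(CC)CC)CC(=C)C[C@H](O)CC#CCO | intermediate
14 | sodium alkenylalanate from trans-hydroalumination of 13, drawn as the cyclic 2,5-dihydro-1,2-oxaluminole with Al on C4 and the C2 alkoxide as its sodium salt | C=C[C@@H](O[Si](CC)(CC)CC)CC(=C)C[C@H]([O-])C/C1=C/CO[Al-]1(OCCOC)OCCOC.[Na+].[Na+] | intermediate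
15 | (2Z,5S,9S)-3-iodo-7-methylidene-9-[(triethylsilyl)oxy]undeca-2,10-diene-1,5-diol | C=C[C@@H](O[Si](CC)(CC)CC)CC(=C)C[C@H](O)C/C(I)=C/CO | intermediate
16 | (2Z,5S,9S)-1,5-bis[(tert-butyldimethylsilyl)oxy]-3-iodo-7-methylidene-9-[(triethylsilyl)oxy]undeca-2,10-diene | C=C[C@@H](O[Si](CC)(CC)CC)CC(=C)C[C@H](O[Si](C)(C)C(C)(C)C)C/C(I)=C/CO[Si](C)(C)C(C)(C)C | intermediate
17 | (2Z,5S,9S)-1,5-bis[(tert-butyldimethylsilyl)oxy]-3-(hydroxymethyl)-7-methylidene-9-[(triethylsilyl)oxy]undeca-2,10-diene | C=C[C@@H](O[Si](CC)(CC)CC)CC(=C)C[C@H](O[Si](C)(C)C(C)(C)C)C/C(CO)=C/CO[Si](C)(C)C(C)(C)C | intermediate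
18 | (2Z,5S,9S)-3-(acetoxymethyl)-1,5-bis[(tert-butyldimethylsilyl)oxy]-7-methylidene-9-[(triethylsilyl)oxy]undeca-2,10-diene | C=C[C@@H](O[Si](CC)(CC)CC)CC(=C)C[C@H](O[Si](C)(C)C(C)(C)C)C/C(COC(C)=O)=C/CO[Si](C)(C)C(C)(C)C | intermediate
19 | (2Z,5S,9S)-3-(acetoxymethyl)-5-[(tert-butyldimethylsilyl)oxy]-7-methylideneundeca-2,10-diene-1,9-diol | C=C[C@@H](O)CC(=C)C[C@H](O[Si](C)(C)C(C)(C)C)C/C(COC(C)=O)=C/CO | intermediate
20 | (2Z,5S,9S)-3-(acetoxymethyl)-5-[(tert-butyldimethylsilyl)oxy]-9-hydroxy-7-methylideneundeca-2,10-dienal | C=C[C@@H](O)CC(=C)C[C@H](O[Si](C)(C)C(C)(C)C)C/C(COC(C)=O)=C/C=O | intermediate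
21 | (3S,7S,9Z)-9-(acetoxymethyl)-7-[(tert-butyldimethylsilyl)oxy]-5-methylidene-11-oxoundeca-1,9-dien-3-yl 2-(bromomethyl)prop-2-enoate | C=C[C@@H](OC(=O)C(=C)CBr)CC(=C)C[C@H](O[Si](C)(C)C(C)(C)C)C/C(COC(C)=O)=C/C=O | intermediate
22 | (2Z,5S)-3-(acetoxymethyl)-7-{[(2S)-4-(bromomethyl)-5-oxo-2,5-dihydrofuran-2-yl]methyl}-5-[(tert-butyldimethylsilyl)oxy]octa-2,7-dienal | BrCC1=C[C@H](CC(=C)C[C@H](O[Si](C)(C)C(C)(C)C)C/C(COC(C)=O)=C/C=O)OC1=O | intermediate
23 | (2S,4Z,6R,7S,8S)-15-acetoxy-2-[(tert-butyldimethylsilyl)oxy]-6-hydroxygermacra-4,10(14),11(13)-trien-12,8-olide | C=C1C[C@H](O[Si](C)(C)C(C)(C)C)C/C(COC(C)=O)=C/[C@@H](O)[C@@H]2C(=C)C(=O)O[C@H]2C1 | intermediate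
24 | (2S,4Z,6R,7R,8S)-15-acetoxy-2-[(tert-butyldimethylsilyl)oxy]-8-hydroxygermacra-4,10(14),11(13)-trien-12,6-olide | C=C1C[C@H](O[Si](C)(C)C(C)(C)C)C/C(COC(C)=O)=C/[C@H]2OC(=O)C(=C)[C@@H]2[C@@H](O)C1 | intermediate
25 | (2S,4Z,6R,7R,8S)-8,15-diacetoxy-2-[(tert-butyldimethylsilyl)oxy]germacra-4,10(14),11(13)-trien-12,6-olide | C=C1C[C@H](O[Si](C)(C)C(C)(C)C)C/C(COC(C)=O)=C/[C@H]2OC(=O)C(=C)[C@@H]2[C@@H](OC(C)=O)C1 | intermediate
26 | (2S,4Z,6R,7R,8S)-8,15-diacetoxy-2-hydroxygermacra-4,10(14),11(13)-trien-12,6-olide | C=C1C[C@H](O)C/C(COC(C)=O)=C/[C@H]2OC(=O)C(=C)[C@@H]2[C@@H](OC(C)=O)C1 | intermediate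
27 | (4Z,6R,7R,8S)-8,15-diacetoxy-2-oxogermacra-4,10(14),11(13)-trien-12,6-olide (CNP0183179.1) | C=C1CC(=O)C/C(COC(C)=O)=C/[C@H]2OC(=O)C(=C)[C@@H]2[C@@H](OC(C)=O)C1 | target

**Count and risks**

Total steps: 18. Longest linear sequence: 18 steps (1 and 2 to 27); 6 and 10 are bought and enter at steps 4 and 5.

Steps most likely to fail:

1. Step 14 (ring closure). What may go wrong: oligomerisation at the concentration the organochromium species needs, loss of facial control through a boat or open transition state, or reductive opening of the butenolide by β-elimination from the transposed allylchromium isomer. Fallback, setting out from 22 and returning at 23: the allylic bromide is converted with bis(pinacolato)diboron and Pd2(dba)3 (cat.) in toluene into the allylboronate F1, an isolable nucleophile that needs no reductant. F1 is then cyclised at high dilution with Sc(OTf)3 (cat.) in toluene by intramolecular allylboration through a closed chair transition state, and aqueous work-up of the borate gives 23.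

2. Step 15 (lactone relocation). What may go wrong: the acyl-transfer equilibrium stays on the side of the 8,12-olide, or the base moves the exocyclic alkene into the lactone ring. Fallback, setting out from 23 and returning at 25, replaces the equilibrium by a gated sequence. Silylation (Et3SiCl, imidazole) gives the C6 triethylsilyl ether of 23 F2. Me3Al with N,O-dimethylhydroxylamine hydrochloride in CH2Cl2 opens the lactone to the N-methoxy-N-methylamide and also cleaves the C15 acetate, giving the 8,15-diol amide F3. Ac2O/pyridine gives the 8,15-diacetate F4. Pyridinium p-toluenesulfonate in MeOH removes the triethylsilyl group to give the C6 hydroxy amide F5, which has only the C6 hydroxyl free and lactonises onto the amide with p-TsOH (cat.) in toluene to give 25.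

3. Step 8 (hydroxymethyl transfer). What may go wrong: competing butyl transfer from tin and protodeiodination at the hindered trisubstituted alkenyl iodide. Fallback, setting out from 16 and returning at 17: methoxycarbonylation (PdCl2(PPh3)2, CO (1 atm), MeOH, Et3N, DMF, 60 °C) gives the methyl (Z)-enoate F6 with retention of geometry, and i-Bu2AlH (CH2Cl2, −78 °C) reduces the ester to the allylic alcohol 17.

**Further compounds**

F1 | step 14 | (2Z,5S)-3-(acetoxymethyl)-5-[(tert-butyldimethylsilyl)oxy]-7-{[(2S)-5-oxo-4-[(4,4,5,5-tetramethyl-1,3,2-dioxaborolan-2-yl)methyl]-2,5-dihydrofuran-2-yl]methyl}octa-2,7-dienal | CC1(C)OB(CC2=C[C@H](CC(=C)C[C@H](O[Si](C)(C)C(C)(C)C)C/C(COC(C)=O)=C/C=O)OC2=O)OC1(C)C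
F2 | step 15 | C6 triethylsilyl ether of 23 (all stereocentres as in 23) | C=C1C[C@H](O[Si](C)(C)C(C)(C)C)C/C(COC(C)=O)=C/[C@@H](O[Si](CC)(CC)CC)[C@@H]2C(=C)C(=O)O[C@H]2C1
F3 | step 15 | ring-opened N-methoxy-N-methyl 2-substituted acrylamide from F2 with free C8 and C15 hydroxyls (stereocentres as in 23) | C=C1C[C@H](O[Si](C)(C)C(C)(C)C)C/C(CO)=C/[C@@H](O[Si](CC)(CC)CC)[C@H](C(=C)C(=O)N(C)OC)[C@@H](O)C1
F4 | step 15 | 8,15-diacetate of F3 | C=C1C[C@H](O[Si](C)(C)C(C)(C)C)C/C(COC(C)=O)=C/[C@@H](O[Si](CC)(CC)CC)[C@H](C(=C)C(=O)N(C)OC)[C@@H](OC(C)=O)C1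
F5 | step 15 | C6 hydroxy amide from F4 after loss of the triethylsilyl group | C=C1C[C@H](O[Si](C)(C)C(C)(C)C)C/C(COC(C)=O)=C/[C@@H](O)[C@H](C(=C)C(=O)N(C)OC)[C@@H](OC(C)=O)C1
F6 | step 8 | methyl (Z)-enoate from 16, CO2Me in place of iodine on C4 | C=C[C@@H](O[Si](CC)(CC)CC)CC(=C)C[C@H](O[Si](C)(C)C(C)(C)C)C/C(C(=O)OC)=C/CO[Si](C)(C)C(C)(C)C
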